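**Assumptions (one line each)**
- The target SMILES has no stereocentres, so it is achiral and "single enantiomer" is moot. No step needs stereocontrol.
- Both C–C bond-forming events on the resorcinol ring are assumed to occur at the positions ortho to OMe and ortho/para to the OH groups, not at the crowded position between the two OH groups. This follows the usual resorcinol reactivity pattern.

**Retrosynthetic overview**
1. Disconnect the C3-aryl bond (Suzuki coupling): 3-bromo-2H-chromene plus 2,4-dihydroxyphenylboronic acid.
2. Form the pyran ring by a phenylboronic-acid-templated ortho-hydroxyalkylation of a prenylated 5-methoxyresorcinol with 2-bromoacrolein. Dehydration gives a transient dearomatised o-quinone methide, which closes by oxa-6π electrocyclisation to the 3-bromo-2H-chromene. This is the key step.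
3. The prenylated phenol comes from desymmetrising C-prenylation of the mirror-symmetric 5-methoxyresorcinol with prenyl bromide.
4. Ring order: the pyran ring is made in step 2, and the resorcinol B-ring is attached last by cross-coupling.

---

**Step 1**
Reactants: 1 (5-methoxyresorcinol, 3,5-dihydroxyanisole); 2 (prenyl bromide, 1-bromo-3-methylbut-2-ene)
Product: 3 (5-methoxy-4-(3-methylbut-2-en-1-yl)benzene-1,3-diol)
Conditions: 1 (3 equiv) and KOH (3.3 equiv) in H2O, 0 °C; add 2 (1 equiv); rt, 3 h; then aq. HCl work-up.
Reagents that add atoms: prenyl bromide, CC(C)=CCBr (adds the prenyl group).
Why: Phenoxide C-alkylation in water goes through a transient dearomatised cyclohexadienone that re-aromatises by tautomerisation; this is the Friedel–Crafts-type C-prenylation of phloroglucinol-type phenols. Water H-bonds the phenoxide oxygen, which favours C- over O-alkylation. Attack at the C2/C6 site, ortho to OMe and ortho/para to the OH groups, breaks the mirror symmetry of 1. Excess 1 suppresses di-prenylation. No stereocentre is formed.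

**Step 2**
Reactants: 3 (prenylated phenol); 4 (2-bromoacrolein)
Product: 5 (3-bromo-5-methoxy-6-(3-methylbut-2-en-1-yl)-2H-chromen-7-ol)
Conditions: 4 (2 equiv), PhB(OH)2 (1.0 equiv), AcOH (1 equiv), toluene, 90 °C, sealed tube, 12 h, under argon.
Reagents that add atoms: none beyond reactant 4. PhB(OH)2 is a removable template.
Why: Proposed new method: the phenol forms an aryl boronate that binds the enal's aldehyde and delivers it to the ortho carbon by 1,2-addition, which suppresses Michael addition. Loss of water gives a dearomatised o-quinone methide, O=C–C=CH–C(Br)=CH2, which closes by oxa-6π electrocyclisation to the 2H-chromene with C4 from the CHO carbon and C2 from the CH2 terminus. The closest known reaction is the phenylboronic-acid-mediated phenol–enal annulation to 2,2-disubstituted 2H-chromenes, extended here to an α-bromo enal with an unsubstituted β-carbon. The mildly acidic conditions leave the prenyl alkene intact.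

**Step 3**
Reactants: 5 (3-bromochromene); 6 (2,4-dihydroxyphenylboronic acid)
Product: 7 (dehydroglyasperin C)
Conditions: 6 (2.0 equiv), Pd(OAc)2 (5 mol %), SPhos (10 mol %), K3PO4 (4 equiv), dioxane/H2O 4:1, 80 °C, 4 h, under argon.
Reagents that add atoms: none beyond reactant 6.
Why: Suzuki–Miyaura coupling of a vinyl bromide with an arylboronic acid. The aqueous K3PO4/SPhos system tolerates free phenols and the prenyl alkene, and the excess boronic acid offsets protodeboronation. No stereocentre is formed, and the chromene C3=C4 alkene is retained.

---

**Compound list**
1 | 5-methoxyresorcinol (3,5-dihydroxyanisole) | COc1cc(O)cc(O)c1 | starting material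
2 | prenyl bromide | CC(C)=CCBr | starting material
3 | 5-methoxy-4-prenylbenzene-1,3-diol | COc1cc(O)cc(O)c1CC=C(C)C | intermediate
4 | 2-bromoacrolein | C=C(Br)C=O | starting material
5 | 3-bromo-5-methoxy-6-prenyl-2H-chromen-7-ol | COc1c2C=C(Br)COc2cc(O)c1CC=C(C)C | intermediate
6 | 2,4-dihydroxyphenylboronic acid | OB(O)c1ccc(O)cc1O | starting material
7 | dehydroglyasperin C (achiral) | COc1c2c(cc(O)c1CC=C(C)C)OCC(c1ccc(O)cc1O)=C2 | target

**Total step count:** 3
**Longest linear sequence:** 3 steps (1 → 3 → 5 → 7)

**Three steps most likely to fail**
1. **Step 2 (pyran annulation).** Risks are Michael addition or polymerisation of 2-bromoacrolein, and ring closure at the wrong ortho site, namely the carbon between the two OH groups.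
   - Fallback: change the strategy to a benzopyrylium route. Condense 3 with a protected 2-aryl-malondialdehyde or vinamidinium to give an isoflavylium salt, then reduce it regioselectively at C2 (hydride), with deprotection.
2. **Step 1 (mono-C-prenylation).** Risks are O-prenylation, di-prenylation, prenylation at the C4 position between the two OH groups, and acid-driven chromane formation.
   - Fallback: brominate 1 regioselectively at C2 (NBS), then install the prenyl group by Pd-catalysed cross-coupling with a prenyl-B(pin) or prenylzinc reagent.
3. **Step 3 (Suzuki with an unprotected polyphenol).** Risks are protodeboronation of the electron-rich 2-hydroxyarylboronic acid and Pd(0) ionisation of the allylic aryl ether in the chromene.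
   - Fallback: drop the coupling. Use a 2-(2,4-bis-silyloxyphenyl)acrolein in place of 2-bromoacrolein in step 2, which gives the 3-aryl chromene directly, then remove the silyl groups with TBAF.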